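## The problem

The target 20 is an 8–5′ neolignan acid built on a 2,3-dihydrobenzofuran. Ring A (the benzo ring, C3a–C7a) carries a methoxy group at C7 and an (E)-propenoic acid at C5. Ring B (O1, C2, C3, C3a, C7a) carries a hydroxymethyl group at C3, and C2 bears a 4-hydroxy-3,5-dimethoxyphenyl group (ring C).

There are two adjacent stereocentres, C2 (S) and C3 (R), trans to each other. They are unequal. C2 is a benzylic ether carbon para to the free phenol of ring C and can open and re-close through a quinone methide, so it follows C3. C3 has no such path and must be set in absolute terms, so C3 can control C2 but not the reverse.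

The molecule does not tolerate rough handling. The ring C phenol is easily oxidised, the C2–O1 bond ionises in strong acid, a second oxidation would aromatise ring B to a benzofuran, and the cinnamic acid rules out hydrogenolysis and strong hydride donors late in the route. The chain problem is to join rings A and C through a three-carbon unit (C2, C3 and the hydroxymethyl carbon) with ring A on the central carbon.

The enabling feature is that C2 sits para to the hydroxyl of ring C while O1 on C7a is five atoms away. Oxidation of the 4-alkyl-2,6-dimethoxyphenol makes C2 the exocyclic carbon of a para-quinone methide, and O1 can close ring B onto it. The acrylate para to O1 makes ring A harder to oxidise and so helps keep the oxidation on ring C.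

## Retrosynthesis

**Carboxylic acid.** No skeletal bond is cut: acid 20 is traced to methyl ester 19. An ester is kept through the oxidation because a free acid would bind to the silver oxidant and make the late intermediates hard to purify. A methyl ester is preferred to a tert-butyl ester, whose acidic removal would endanger the C2–O1 bond. The forward step is a hydroxide saponification that must leave ring B closed, which is reasonable because C3 bears no acidifying group.

**Ring B.** The O1–C2 bond of 19 is cut to give bisphenol 17, by way of para-quinone methide 18. The neighbouring cuts are O1–C7a (aryl ether formation, which needs a leaving group on ring A and a stereodefined C2 alcohol) or the C–C bonds of ring B (which put both stereocentres in play at once). The O1–C2 cut at the quinone methide level needs neither a leaving group nor stereocontrol at C2. It reduces the problem to an open-chain 2,3-diarylpropan-1-ol with one stereocentre. The forward reaction must oxidise only the ring C phenol and close trans. The hydroxymethyl group is left free because it could close only a four-membered ring.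

**Phenols and alcohol.** 17 is traced to bis(benzyl ether) 16, and 16 to imide 14 by way of aldehyde 15; no skeletal bond is cut. Benzyl ethers pass through zinc enolate coupling, strong acid, amide base and borohydride. They can be removed by a boron Lewis acid with a cation scavenger without touching the acrylate, where hydrogenolysis would not. The forward reduction of the imide must spare the methyl cinnamate unit, which calls for a mild borohydride in aqueous solvent.

**Stereocentre.** The bond between the future C3 and the future C2 in 14 is cut to give arylacetyl imide 12 and benzylic bromide 4, joined through sodium enolate 13. The neighbouring cut, C3–C3a (arylation of a 3-arylpropanoyl imide), is less predictable in its sense of induction. Benzylation of an arylacetyl oxazolidinone enolate is the standard solution, and the two halves are of similar size. The forward step must deliver the (R) centre: the chelated Z-enolate of the (R)-4-benzyl auxiliary is attacked on the face away from the benzyl group.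

**Arylacetic acid.** 12 is cut at the N–acyl bond to acid 9 and oxazolidinone 10 (through mixed anhydride 11). Acid 9 comes from tert-butyl ester 8, and 8 is cut at the aryl–CH2 bond to aryl bromide 7 and a zinc ester enolate. The tert-butyl ester is what lets the acetic acid be freed beside the methyl cinnamate unit. 7 is cut at the alkene to aldehyde 6 (stabilised ylide olefination), and 6 is the benzyl ether of 5-bromovanillin 5, in which bromide, phenol, methoxy and formyl groups already stand as in ring A. Installing the acrylate first means the formyl group never needs protection; in return the cinnamate must survive every later step, which fixes the choice of reagents.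

**Electrophile.** Bromide 4 is traced through alcohol 3 and aldehyde 2 to syringaldehyde 1, which carries the whole of ring C.

## Roads not taken

**Alternative 1:** The cut runs through C2–aryl (ring C) and C3–C3a at once, so the C2–C3 unit arrives as an alkene. Forward, aryllithium A4 would add to (E)-alkenylboronate A3 to give boron ate complex A5. Under a palladium catalyst with a chiral ferrocene-based bisphosphine, A5 would react with aryl triflate A2: the ring C aryl migrates from boron to the future C2 while palladium delivers ring A to the future C3, anti across the alkene, giving boronic ester A1.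
- Merits: three pieces of similar size meet in one catalytic, enantioselective step that fixes both stereocentres and the whole skeleton except the acrylate; no auxiliary is needed.
- Weak points: β-substituted alkenylboronates and ortho-alkoxy aryl triflates are both at the demanding edge of this coupling. The C2 centre set at boron is then spent, because after C–B oxidation the benzylic position para to an oxygenated ring closes through a cation or quinone methide and ends trans whatever its configuration. The ring A ester still needs reduction, oxidation and olefination to become the acrylate. Acetal protecting groups must come off with acid next to the acid-labile C2–O1 bond.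
- Comparison: on catalyst economy and convergence this road is better than the chosen plan, which spends a stoichiometric auxiliary and a longer linear line. The chosen plan sets against it an alkylation whose sense of induction is predictable for this substitution pattern, an acrylate in place from the second step of the main line, and a ring closure that needs no activation of C2.

**Alternative 2:** The cut removes C2–C3 and O1–C2 together, so C2 arrives as a one-carbon unit. Forward, base would eliminate sulfinate from phenol sulfone A7 to unveil ortho-quinone methide A9 on ring A, and would deprotonate the benzylic carbon of chiral sulfonium salt A8 (whichever enantiomer gives (2S,3R)-A6). That carbon adds to the methide carbon (C2–C3), and the phenoxide then displaces the sulfur group (O1–C2), giving trans-dihydrobenzofuran A6.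
- Merits: fully convergent; ring B and both stereocentres form in one step; the trans geometry follows from anti addition and invertive closure; no electron-rich phenol has to be oxidised.
- Weak points: A9 has hydrogens next to the methide carbon and can tautomerise by a 1,5-hydrogen shift before it is trapped. Absolute control of both centres rests on a stoichiometric chiral sulfur auxiliary acting on a semi-stabilised, very electron-rich benzylic carbanion, where reversible addition usually erodes enantioselectivity. After the key step a Heck reaction at the bromide, two deprotections and an ester hydrolysis remain.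
- Comparison: it reaches the ring system in fewer steps and avoids the chemoselective oxidation, which is a real advantage. The chosen plan sets against it that the one centre that matters (C3) comes from a reliable auxiliary alkylation and C2 simply follows; here the enantiomeric purity of the whole molecule would hang on the least predictable event.

**Alternative 3:** The cut is C3–C3a, read as the result of a 1,2-aryl shift, so the dihydrofuran is the ring-contracted form of a chroman-4-one. Forward, enantioenriched flavanone A11 would be treated with a hypervalent iodine diacetate in acidic orthoformate. The enol ether is iodinated at the CH2 carbon, the ring A carbon migrates from the ketal carbon to that carbon with loss of the iodane, and the old carbonyl carbon becomes the ester of A10.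
- Merits: a known reaction class for flavanones; stereospecific, so the C2 configuration of A11 is carried over and the trans relation is intrinsic; A11 is within reach of a catalytic asymmetric conjugate addition.
- Weak points: with an oxygen-rich 2-aryl group, competing migration of that aryl group (isoflavone formation) and dehydrogenation (flavone formation) gain ground, which is why the ring C phenol must be acylated. The flavanone stereocentre can racemise by reversible ring opening in the strongly acidic medium. In A10 the C3 hydrogen is α to an ester, inviting epimerisation or β-elimination of O1, and the reduction that makes the hydroxymethyl group also strips the acyl group from ring C. The bromide still needs a Heck reaction.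
- Comparison: the step count is comparable or slightly lower and the asymmetric step could be catalytic, both in its favour. The chosen plan sets against it milder conditions for ring C, a C3 centre at the alcohol oxidation level from the outset, and an acrylate carried through.

Key step: step 12

Remark on the chemistry: the Reformatsky reagent BrZnCH2CO2t-Bu is taken as a purchased THF solution, and the target SMILES is read as the trans (2S,3R) isomer.

## Route

Step 1
Reactants: 1 syringaldehyde (4-hydroxy-3,5-dimethoxybenzaldehyde)
Product: 2 4-(benzyloxy)-3,5-dimethoxybenzaldehyde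
Conditions: BnBr, K2CO3, DMF, 60 °C
Reagents that add atoms: benzyl bromide, BrCc1ccccc1
Why: Williamson ether synthesis; the phenoxide para to the formyl group forms easily and DMF overcomes the hindrance of the two flanking methoxy groups.

Step 2
Reactants: 2 4-(benzyloxy)-3,5-dimethoxybenzaldehyde
Product: 3 [4-(benzyloxy)-3,5-dimethoxyphenyl]methanol
Conditions: NaBH4, MeOH/THF, 0 °C
Reagents that add atoms: none
Why: Borohydride reduction of an aromatic aldehyde; nothing else in 2 is reducible.

Step 3
Reactants: 3 [4-(benzyloxy)-3,5-dimethoxyphenyl]methanol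
Product: 4 2-(benzyloxy)-5-(bromomethyl)-1,3-dimethoxybenzene
Conditions: PBr3, CH2Cl2, 0 °C
Reagents that add atoms: phosphorus tribromide, BrP(Br)Br
Why: Bromination of an electron-rich benzylic alcohol with PBr3; the two meta methoxy groups temper the lability of the bromide, which should be used soon after preparation.

Step 4
Reactants: 5 5-bromovanillin (3-bromo-4-hydroxy-5-methoxybenzaldehyde)
Product: 6 4-(benzyloxy)-3-bromo-5-methoxybenzaldehyde
Conditions: BnBr, K2CO3, DMF, 60 °C
Reagents that add atoms: benzyl bromide, BrCc1ccccc1
Why: Williamson ether synthesis on an acidic phenol para to a formyl group; the benzyl ether withstands every step up to its planned removal.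

Step 5
Reactants: 6 4-(benzyloxy)-3-bromo-5-methoxybenzaldehyde
Product: 7 methyl (E)-3-[4-(benzyloxy)-3-bromo-5-methoxyphenyl]prop-2-enoate
Conditions: Ph3P=CHCO2Me, toluene, 80 °C
Reagents that add atoms: methyl (triphenylphosphoranylidene)acetate, COC(=O)C=P(c1ccccc1)(c1ccccc1)c1ccccc1
Why: Wittig olefination with a stabilised ylide, which should give the E alkene under neutral conditions; the aldehyde has no ortho substituent.

Step 6
Reactants: 7 methyl (E)-3-[4-(benzyloxy)-3-bromo-5-methoxyphenyl]prop-2-enoate
Product: 8 methyl (E)-3-[4-(benzyloxy)-3-(2-tert-butoxy-2-oxoethyl)-5-methoxyphenyl]prop-2-enoate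
Conditions: BrZnCH2CO2t-Bu, Pd2(dba)3 (cat.), XPhos (cat.), THF, 50 °C
Reagents that add atoms: (2-tert-butoxy-2-oxoethyl)zinc bromide, CC(C)(C)OC(=O)C[Zn]Br
Why: Negishi coupling of a Reformatsky reagent with an aryl bromide at zerovalent palladium carrying a bulky biarylphosphine; the zinc enolate is too mild to attack the methyl ester or add to the cinnamate.

Step 7
Reactants: 8 methyl (E)-3-[4-(benzyloxy)-3-(2-tert-butoxy-2-oxoethyl)-5-methoxyphenyl]prop-2-enoate
Product: 9 {2-(benzyloxy)-3-methoxy-5-[(E)-3-methoxy-3-oxoprop-1-en-1-yl]phenyl}acetic acid
Conditions: CF3CO2H/CH2Cl2 (1:4), 0 °C to rt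
Reagents that add atoms: none
Why: Acidolysis of the tert-butyl ester with loss of isobutene; the methyl ester, the aryl benzyl ether and the alkene are inert to trifluoroacetic acid for the short time needed.

Step 8
Reactants: 9 {2-(benzyloxy)-3-methoxy-5-[(E)-3-methoxy-3-oxoprop-1-en-1-yl]phenyl}acetic acid; 10 (R)-4-benzyl-1,3-oxazolidin-2-one
Product: 12 methyl (E)-3-{4-(benzyloxy)-3-methoxy-5-[2-oxo-2-((4R)-4-benzyl-2-oxo-1,3-oxazolidin-3-yl)ethyl]phenyl}prop-2-enoate, via mixed pivalic anhydride 11 (not isolated)
Conditions: t-BuCOCl, Et3N, THF, –20 °C; then 10, LiCl, –20 °C to rt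
Reagents that add atoms: none
Why: N-acylation of the oxazolidinone through the mixed pivalic anhydride under LiCl/Et3N activation; no strong base is used, so the acidic arylacetyl position and the cinnamate are not disturbed, and attack occurs at the less hindered arylacetyl carbonyl.

Step 9
Reactants: 12 methyl (E)-3-{4-(benzyloxy)-3-methoxy-5-[2-oxo-2-((4R)-4-benzyl-2-oxo-1,3-oxazolidin-3-yl)ethyl]phenyl}prop-2-enoate; 4 2-(benzyloxy)-5-(bromomethyl)-1,3-dimethoxybenzene
Product: 14 methyl (E)-3-{4-(benzyloxy)-3-[(2R)-1-((4R)-4-benzyl-2-oxo-1,3-oxazolidin-3-yl)-3-(4-benzyloxy-3,5-dimethoxyphenyl)-1-oxopropan-2-yl]-5-methoxyphenyl}prop-2-enoate, via sodium Z-enolate 13 (not isolated)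
Conditions: NaN(SiMe3)2, THF, –78 °C; then 4, –78 to –40 °C
Reagents that add atoms: none
Why: Evans alkylation: the chelated Z-enolate 13 is attacked by the benzylic bromide on the face opposite the 4-benzyl group of the (R)-auxiliary, which sets the new centre as (R); the stabilised, hindered enolate is not expected to add to the electron-rich cinnamate at this temperature.

Step 10
Reactants: 14 methyl (E)-3-{4-(benzyloxy)-3-[(2R)-1-((4R)-4-benzyl-2-oxo-1,3-oxazolidin-3-yl)-3-(4-benzyloxy-3,5-dimethoxyphenyl)-1-oxopropan-2-yl]-5-methoxyphenyl}prop-2-enoate
Product: 16 methyl (E)-3-{4-(benzyloxy)-3-[(2R)-1-(4-benzyloxy-3,5-dimethoxyphenyl)-3-hydroxypropan-2-yl]-5-methoxyphenyl}prop-2-enoate, via aldehyde 15 (not isolated)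
Conditions: NaBH4, THF/H2O (3:1), 0 °C to rt
Reagents that add atoms: none
Why: Reductive removal of the auxiliary: hydride adds to the activated exocyclic imide carbonyl, the hemiaminal collapses to aldehyde 15, and 15 is reduced at once, faster than it can enolise, so the stereocentre is kept; NaBH4 in aqueous THF does not reduce the methyl cinnamate, and 10 is recovered.

Step 11
Reactants: 16 methyl (E)-3-{4-(benzyloxy)-3-[(2R)-1-(4-benzyloxy-3,5-dimethoxyphenyl)-3-hydroxypropan-2-yl]-5-methoxyphenyl}prop-2-enoate
Product: 17 methyl (E)-3-{4-hydroxy-3-[(2R)-1-hydroxy-3-(4-hydroxy-3,5-dimethoxyphenyl)propan-2-yl]-5-methoxyphenyl}prop-2-enoate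
Conditions: BCl3, C6HMe5, CH2Cl2, –78 °C; then MeOH/CHCl3
Reagents that add atoms: none
Why: Lewis-acid debenzylation of aryl benzyl ethers with pentamethylbenzene as a non-basic benzyl cation scavenger; at –78 °C the aryl methyl ethers, the ester and the alkene are left alone, and the scavenger prevents C-benzylation of the electron-rich rings.

Step 12
Reactants: 17 methyl (E)-3-{4-hydroxy-3-[(2R)-1-hydroxy-3-(4-hydroxy-3,5-dimethoxyphenyl)propan-2-yl]-5-methoxyphenyl}prop-2-enoate
Product: 19 methyl (E)-3-[(2S,3R)-2-(4-hydroxy-3,5-dimethoxyphenyl)-3-(hydroxymethyl)-7-methoxy-2,3-dihydro-1-benzofuran-5-yl]prop-2-enoate, via para-quinone methide 18 (not isolated)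
Conditions: Ag2O, CH2Cl2/acetone (4:1), rt, dark, high dilution
Reagents that add atoms: none
Why: Ag2O takes two electrons and two protons from the 4-alkyl-2,6-dimethoxyphenol of ring C in two one-electron stages and so gives para-quinone methide 18, whose exocyclic carbon is the future C2. The closest known reaction type is the Ag2O or DDQ oxidation of 4-alkyl-2,6-dimethoxyphenols to para-quinone methides with intramolecular capture by a phenol, the laboratory form of the ring closure in 8–5 neolignan biosynthesis. The ring A phenol oxygen then adds to the methide carbon in a 5-exo-trig oxa-Michael closure that forms O1–C2, closes ring B and returns ring C to a phenol. The new C2 centre is set by the existing C3 centre: in the envelope transition state the aryl group on C2 and the hydroxymethyl group on C3 take opposite faces, and since the addition can reverse through the ring C phenol the trans isomer is also the thermodynamic one, so (2S,3R) should result. The step needs chemoselectivity between two phenols, and the substrate secures it because ring C, with two ortho methoxy groups and a para alkyl group, is far easier to oxidise than the ring A phenol, which is conjugated to the acrylate. Only the ring C benzylic methylene lies para to the oxidised phenol, so no other methide can form from that ring, and the free primary alcohol cannot compete because it could close only an oxetane. High dilution and exclusion of light hold back intermolecular coupling.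

Step 13
Reactants: 19 methyl (E)-3-[(2S,3R)-2-(4-hydroxy-3,5-dimethoxyphenyl)-3-(hydroxymethyl)-7-methoxy-2,3-dihydro-1-benzofuran-5-yl]prop-2-enoate
Product: 20 (E)-3-[(2S,3R)-2-(4-hydroxy-3,5-dimethoxyphenyl)-3-(hydroxymethyl)-7-methoxy-2,3-dihydro-1-benzofuran-5-yl]prop-2-enoic acid
Conditions: LiOH, THF/H2O (3:1), rt, argon; then 1 M HCl to pH 3
Reagents that add atoms: lithium hydroxide, [Li+].[OH-]
Why: Saponification of a methyl cinnamate by acyl–oxygen cleavage; C3 carries no acidifying group, so base-induced elimination across C3–C2 is not available, and the trans arrangement is the stable one even if C2 were to open and re-close; degassing protects the phenoxides from air.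

## Compound list

1 | syringaldehyde (4-hydroxy-3,5-dimethoxybenzaldehyde) | COc1cc(C=O)cc(OC)c1O | starting material
2 | 4-(benzyloxy)-3,5-dimethoxybenzaldehyde | COc1cc(C=O)cc(OC)c1OCc1ccccc1 | intermediate
3 | [4-(benzyloxy)-3,5-dimethoxyphenyl]methanol | COc1cc(CO)cc(OC)c1OCc1ccccc1 | intermediate
4 | 2-(benzyloxy)-5-(bromomethyl)-1,3-dimethoxybenzene | COc1cc(CBr)cc(OC)c1OCc1ccccc1 | intermediate
5 | 5-bromovanillin (3-bromo-4-hydroxy-5-methoxybenzaldehyde) | COc1cc(C=O)cc(Br)c1O | starting material
6 | 4-(benzyloxy)-3-bromo-5-methoxybenzaldehyde | COc1cc(C=O)cc(Br)c1OCc1ccccc1 | intermediate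
7 | methyl (E)-3-[4-(benzyloxy)-3-bromo-5-methoxyphenyl]prop-2-enoate | COC(=O)/C=C/c1cc(OC)c(OCc2ccccc2)c(Br)c1 | intermediate
8 | methyl (E)-3-[4-(benzyloxy)-3-(2-tert-butoxy-2-oxoethyl)-5-methoxyphenyl]prop-2-enoate | COC(=O)/C=C/c1cc(OC)c(OCc2ccccc2)c(CC(=O)OC(C)(C)C)c1 | intermediate
9 | {2-(benzyloxy)-3-methoxy-5-[(E)-3-methoxy-3-oxoprop-1-en-1-yl]phenyl}acetic acid | COC(=O)/C=C/c1cc(OC)c(OCc2ccccc2)c(CC(=O)O)c1 | intermediate
10 | (R)-4-benzyl-1,3-oxazolidin-2-one | O=C1N[C@H](Cc2ccccc2)CO1 | starting material
11 | mixed anhydride of acid 9 and pivalic acid | COC(=O)/C=C/c1cc(OC)c(OCc2ccccc2)c(CC(=O)OC(=O)C(C)(C)C)c1 | intermediate (not isolated)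
12 | methyl (E)-3-{4-(benzyloxy)-3-methoxy-5-[2-oxo-2-((4R)-4-benzyl-2-oxo-1,3-oxazolidin-3-yl)ethyl]phenyl}prop-2-enoate | COC(=O)/C=C/c1cc(OC)c(OCc2ccccc2)c(CC(=O)N2C(=O)OC[C@H]2Cc2ccccc2)c1 | intermediate
13 | sodium (Z)-enolate of imide 12 | [Na+].[O-]/C(=C\c1cc(/C=C/C(=O)OC)cc(OC)c1OCc1ccccc1)N1C(=O)OC[C@H]1Cc1ccccc1 | intermediate (not isolated)
14 | methyl (E)-3-{4-(benzyloxy)-3-[(2R)-1-((4R)-4-benzyl-2-oxo-1,3-oxazolidin-3-yl)-3-(4-benzyloxy-3,5-dimethoxyphenyl)-1-oxopropan-2-yl]-5-methoxyphenyl}prop-2-enoate | COC(=O)/C=C/c1cc(OC)c(OCc2ccccc2)c([C@@H](Cc2cc(OC)c(OCc3ccccc3)c(OC)c2)C(=O)N2C(=O)OC[C@H]2Cc2ccccc2)c1 | intermediate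
15 | methyl (E)-3-{4-(benzyloxy)-3-[(2R)-1-(4-benzyloxy-3,5-dimethoxyphenyl)-3-oxopropan-2-yl]-5-methoxyphenyl}prop-2-enoate | COC(=O)/C=C/c1cc(OC)c(OCc2ccccc2)c([C@@H](Cc2cc(OC)c(OCc3ccccc3)c(OC)c2)C=O)c1 | intermediate (not isolated)
16 | methyl (E)-3-{4-(benzyloxy)-3-[(2R)-1-(4-benzyloxy-3,5-dimethoxyphenyl)-3-hydroxypropan-2-yl]-5-methoxyphenyl}prop-2-enoate | COC(=O)/C=C/c1cc(OC)c(OCc2ccccc2)c([C@@H](Cc2cc(OC)c(OCc3ccccc3)c(OC)c2)CO)c1 | intermediate
17 | methyl (E)-3-{4-hydroxy-3-[(2R)-1-hydroxy-3-(4-hydroxy-3,5-dimethoxyphenyl)propan-2-yl]-5-methoxyphenyl}prop-2-enoate | COC(=O)/C=C/c1cc(OC)c(O)c([C@@H](Cc2cc(OC)c(O)c(OC)c2)CO)c1 | intermediate (key-step precursor)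
18 | methyl (E)-3-{3-[(2R)-1-(3,5-dimethoxy-4-oxocyclohexa-2,5-dien-1-ylidene)-3-hydroxypropan-2-yl]-4-hydroxy-5-methoxyphenyl}prop-2-enoate (para-quinone methide) | COC(=O)/C=C/c1cc(OC)c(O)c([C@@H](C=C2C=C(OC)C(=O)C(OC)=C2)CO)c1 | intermediate (not isolated)
19 | methyl (E)-3-[(2S,3R)-2-(4-hydroxy-3,5-dimethoxyphenyl)-3-(hydroxymethyl)-7-methoxy-2,3-dihydro-1-benzofuran-5-yl]prop-2-enoate | COc1cc([C@H]2Oc3c(OC)cc(/C=C/C(=O)OC)cc3[C@@H]2CO)cc(OC)c1O | intermediate (key-step product)
20 | (E)-3-[(2S,3R)-2-(4-hydroxy-3,5-dimethoxyphenyl)-3-(hydroxymethyl)-7-methoxy-2,3-dihydro-1-benzofuran-5-yl]prop-2-enoic acid | COc1cc([C@H]2Oc3c(OC)cc(/C=C/C(=O)O)cc3[C@@H]2CO)cc(OC)c1O | target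

## Step count and least certain steps

Total step count: 13. Longest linear sequence: 10 steps (steps 4 to 13, from 5-bromovanillin 5); steps 1 to 3 prepare bromide 4.

**Step 12 (key step).** The most likely failure is over-oxidation: product 19 still has a free ring C phenol para to the C2–H bond, so a second oxidation followed by aromatisation of ring B would erase both stereocentres. Tautomerisation of the quinone methide toward a stilbene (loss of C3) and intermolecular phenoxyl coupling through ring A are the other risks. The fallback separates oxidation from ring closure. It sets out from 17: DDQ (1.05 equiv) in CH2Cl2/MeOH at 0 °C acts as a hydride-abstracting, two-electron oxidant, and the large excess of methanol should capture the quinone methide as benzylic methyl ether F1 (both epimers at the new carbon; any 19 formed directly is carried along). F1, now free of oxidant, would be treated with catalytic camphorsulfonic acid in CH2Cl2; the para-hydroxybenzylic ether ionises and the ring A phenol closes under thermodynamic control to the trans isomer. The fallback comes back at 19.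

**Step 9.** What may go wrong is loss of the auxiliary from the arylacetyl enolate on warming, conjugate addition of the enolate to the cinnamate of a second molecule, and base-mediated epimerisation of the α-aryl product that erodes the diastereoselectivity. The fallback replaces auxiliary alkylation by carboxylate-directed asymmetric hydrogenation. It sets out from 9 and 2: Perkin condensation (Ac2O, Et3N, 110 °C) should give (E)-2,3-diarylacrylic acid F2, with the two aryl groups cis. Hydrogenation with Ru(OAc)2(BINAP) (the ligand antipode that delivers the R acid), H2, MeOH would then give propanoic acid F3; an unsaturated ester lacking a free acid is not a substrate for this catalyst. F3 would be converted with i-BuOCOCl and N-methylmorpholine (THF, –15 °C) into mixed carbonic anhydride F4 and reduced in the same flask with NaBH4/H2O. The fallback comes back at 16.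

**Step 10.** Hydride attack at the hindered exocyclic carbonyl may be slow, so that opening of the oxazolidinone ring, reduction of the cinnamate ester or epimerisation α to the carbonyl catch up. The fallback sets out from 14: EtSLi (from EtSH and n-BuLi, THF, 0 °C) displaces the auxiliary as a small soft nucleophile to give S-ethyl thioester F5. F5 is far more electrophilic than the methyl cinnamate and would be reduced with NaBH4 in EtOH at 0 °C. The fallback comes back at 16.

**Step 6.** Oxidative addition and transmetalation at a bromide flanked by a benzyloxy group may be sluggish, leaving room for protonation of the zinc enolate and hydrodebromination. The fallback changes to an sp2–sp2 coupling and sets out from 7. Suzuki–Miyaura coupling with (E)-2-(2-ethoxyvinyl)-4,4,5,5-tetramethyl-1,3,2-dioxaborolane (PdCl2(dppf), K3PO4, dioxane/H2O, 80 °C) should give enol ether F6. Mild aqueous HCl in THF would hydrolyse it to arylacetaldehyde F7, and Pinnick oxidation (NaClO2, NaH2PO4, 2-methyl-2-butene, t-BuOH/H2O) would give the acid. The fallback comes back at 9.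

**Step 13.** Under hydroxide the ring C phenoxide may push ring B open by retro-oxa-Michael cleavage of C2–O1, followed by hydration or elimination, and the phenoxides may be oxidised by air. The fallback changes the order of the last two operations and sets out from 17. Saponification (LiOH, THF/H2O, rt), where there is no ring to open, should give seco acid F8. The oxidative cyclisation would then be run on the free acid with the metal-free oxidant DDQ (1.05 equiv) in 1,4-dioxane at rt. The fallback comes back at 20.

## Further compounds

F1 | step 12 | methyl (E)-3-{4-hydroxy-3-[(2R)-1-hydroxy-3-(4-hydroxy-3,5-dimethoxyphenyl)-3-methoxypropan-2-yl]-5-methoxyphenyl}prop-2-enoate (both epimers at the methoxy-bearing carbon) | COC(=O)/C=C/c1cc(OC)c(O)c([C@@H](C(OC)c2cc(OC)c(O)c(OC)c2)CO)c1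
F2 | step 9 | (E)-3-(4-benzyloxy-3,5-dimethoxyphenyl)-2-{2-(benzyloxy)-3-methoxy-5-[(E)-3-methoxy-3-oxoprop-1-en-1-yl]phenyl}prop-2-enoic acid | COC(=O)/C=C/c1cc(OC)c(OCc2ccccc2)c(/C(C(=O)O)=C\c2cc(OC)c(OCc3ccccc3)c(OC)c2)c1
F3 | step 9 | (2R)-3-(4-benzyloxy-3,5-dimethoxyphenyl)-2-{2-(benzyloxy)-3-methoxy-5-[(E)-3-methoxy-3-oxoprop-1-en-1-yl]phenyl}propanoic acid | COC(=O)/C=C/c1cc(OC)c(OCc2ccccc2)c([C@@H](Cc2cc(OC)c(OCc3ccccc3)c(OC)c2)C(=O)O)c1
F4 | step 9 | mixed isobutyl carbonic anhydride of acid F3 | COC(=O)/C=C/c1cc(OC)c(OCc2ccccc2)c([C@@H](Cc2cc(OC)c(OCc3ccccc3)c(OC)c2)C(=O)OC(=O)OCC(C)C)c1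
F5 | step 10 | S-ethyl (2R)-3-(4-benzyloxy-3,5-dimethoxyphenyl)-2-{2-(benzyloxy)-3-methoxy-5-[(E)-3-methoxy-3-oxoprop-1-en-1-yl]phenyl}propanethioate | COC(=O)/C=C/c1cc(OC)c(OCc2ccccc2)c([C@@H](Cc2cc(OC)c(OCc3ccccc3)c(OC)c2)C(=O)SCC)c1
F6 | step 6 | methyl (E)-3-{4-(benzyloxy)-3-[(E)-2-ethoxyethenyl]-5-methoxyphenyl}prop-2-enoate | COC(=O)/C=C/c1cc(OC)c(OCc2ccccc2)c(/C=C/OCC)c1
F7 | step 6 | methyl (E)-3-[4-(benzyloxy)-3-methoxy-5-(2-oxoethyl)phenyl]prop-2-enoate | COC(=O)/C=C/c1cc(OC)c(OCc2ccccc2)c(CC=O)c1
F8 | step 13 | (E)-3-{4-hydroxy-3-[(2R)-1-hydroxy-3-(4-hydroxy-3,5-dimethoxyphenyl)propan-2-yl]-5-methoxyphenyl}prop-2-enoic acid | OC(=O)/C=C/c1cc(OC)c(O)c([C@@H](Cc2cc(OC)c(O)c(OC)c2)CO)c1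
A1 | alternative 1 | anti secondary pinacol boronic ester carrying ring A on the silyloxymethyl-bearing carbon and ring C on the boron-bearing carbon | COCOc1c(OC)cc(C(=O)OC)cc1[C@H](CO[Si](C)(C)C(C)(C)C)[C@H](B1OC(C)(C)C(C)(C)O1)c1cc(OC)c(OCOC)c(OC)c1
A2 | alternative 1 | methyl 3-methoxy-4-(methoxymethoxy)-5-(trifluoromethylsulfonyloxy)benzoate | COCOc1c(OC)cc(C(=O)OC)cc1OS(=O)(=O)C(F)(F)F
A3 | alternative 1 | (E)-tert-butyldimethyl{[3-(4,4,5,5-tetramethyl-1,3,2-dioxaborolan-2-yl)prop-2-en-1-yl]oxy}silane | CC(C)(C)[Si](C)(C)OC/C=C/B1OC(C)(C)C(C)(C)O1
A4 | alternative 1 | [3,5-dimethoxy-4-(methoxymethoxy)phenyl]lithium | [Li]c1cc(OC)c(OCOC)c(OC)c1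
A5 | alternative 1 | lithium boron ate complex of A3 and A4 | [Li+].CC(C)(C)[Si](C)(C)OC/C=C/[B-]1(OC(C)(C)C(C)(C)O1)c1cc(OC)c(OCOC)c(OC)c1
A6 | alternative 2 | trans-5-bromo-7-methoxy-2-(3,5-dimethoxy-4-pivaloyloxyphenyl)-3-(tert-butyldimethylsilyloxymethyl)-2,3-dihydrobenzofuran, (2S,3R) | COc1cc([C@H]2Oc3c(OC)cc(Br)cc3[C@@H]2CO[Si](C)(C)C(C)(C)C)cc(OC)c1OC(=O)C(C)(C)C
A7 | alternative 2 | 4-bromo-2-[2-(tert-butyldimethylsilyloxy)-1-(4-methylphenylsulfonyl)ethyl]-6-methoxyphenol (racemic) | COc1cc(Br)cc(C(CO[Si](C)(C)C(C)(C)C)S(=O)(=O)c2ccc(C)cc2)c1O
A8 | alternative 2 | trans-1-[(3,5-dimethoxy-4-pivaloyloxyphenyl)methyl]-2,5-dimethylthiolanium trifluoromethanesulfonate (one enantiomer; thiolane stereocentres left unspecified in the SMILES) | CC1CCC(C)[S+]1Cc1cc(OC)c(OC(=O)C(C)(C)C)c(OC)c1.[O-]S(=O)(=O)C(F)(F)F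
A9 | alternative 2 | 4-bromo-6-[2-(tert-butyldimethylsilyloxy)ethylidene]-2-methoxycyclohexa-2,4-dien-1-one (ortho-quinone methide) | COC1=CC(Br)=CC(=CCO[Si](C)(C)C(C)(C)C)C1=O
A10 | alternative 3 | methyl trans-5-bromo-7-methoxy-2-(3,5-dimethoxy-4-pivaloyloxyphenyl)-2,3-dihydrobenzofuran-3-carboxylate | COc1cc([C@H]2Oc3c(OC)cc(Br)cc3[C@@H]2C(=O)OC)cc(OC)c1OC(=O)C(C)(C)C
A11 | alternative 3 | (2S)-6-bromo-8-methoxy-2-(3,5-dimethoxy-4-pivaloyloxyphenyl)chroman-4-one | COc1cc([C@@H]2CC(=O)c3cc(Br)cc(OC)c3O2)cc(OC)c1OC(=O)C(C)(C)C
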